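Ring C of the flavonol is cut at O1–C2 and C3–C4. This gives a ring A salicylaldehyde, whose formyl carbon is C4 and whose free hydroxyl is O1, and a ring B β-nitrostyrene that brings C2 and C3. The feature used is that C3 lies between two electrophilic carbons, C2 and C4. A nitro group on C3 polarises C2 for attack by O1, turns C3 into a nitronate that bonds to C4, and is later exchanged for the C3 oxygen. One amine-mediated operation thus forms both bonds and closes ring C. The precursors are 6-(benzyloxy)-2-hydroxy-3,4-dimethoxybenzaldehyde and 3,5-bis(benzyloxy)-4-methoxy-β-nitrostyrene, so a single hydrogenolysis ends the route.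

Key step: step 10

Remark on ring A regiochemistry: the hydroxyl already present in the ring A starting aldehyde stands next to a methoxy group and must become O1, while the oxygen created from its formyl carbon must carry the benzyl group (future 5-OH). Benzylating first and oxidising afterwards would swap these roles and lead to the 5,6,7-oxygenated isomer, so the native hydroxyl is masked as a MOM ether for three steps.

Remark on stereochemistry: the target is achiral. The sp3 centres formed at C2, C3 and C4 on the way are racemic, need no control, and disappear when ring C becomes the pyranone.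

Step 1
Reactants: 1 3-hydroxy-4,5-dimethoxybenzaldehyde
Product: 2 3,4-dimethoxy-5-(methoxymethoxy)benzaldehyde
Conditions: MOMCl, i-Pr2NEt, CH2Cl2, 0 °C to rt
Reagents that add atoms: chloromethyl methyl ether (MOMCl), COCCl
Why: Williamson-type O-alkylation of the phenol with the reactive α-chloro ether masks the hydroxyl that must later become O1 as a base- and peracid-stable acetal, and the aldehyde does not react with these reagents.

Step 2
Reactants: 2 3,4-dimethoxy-5-(methoxymethoxy)benzaldehyde
Product: 4 3,4-dimethoxy-5-(methoxymethoxy)phenol, via aryl formate 3 (not isolated)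
Conditions: mCPBA, CH2Cl2, 0 °C to rt; aq NaHCO3 wash, concentrate; K2CO3 (cat.), MeOH, rt
Reagents that add atoms: 3-chloroperoxybenzoic acid (mCPBA), OOC(=O)c1cccc(Cl)c1
Why: Baeyer–Villiger oxidation of a trialkoxybenzaldehyde goes with aryl migration because the electron-rich ring is the better migrating group, and the aryl formate is labile enough that base-catalysed transesterification with methanol frees the phenol without touching the MOM acetal.

Step 3
Reactants: 4 3,4-dimethoxy-5-(methoxymethoxy)phenol
Product: 5 5-(benzyloxy)-1,2-dimethoxy-3-(methoxymethoxy)benzene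
Conditions: BnBr, K2CO3, DMF, rt to 50 °C
Reagents that add atoms: benzyl bromide, BrCc1ccccc1
Why: Williamson ether synthesis on the only free hydroxyl puts the benzyl group on the oxygen that ends as the 5-OH of ring A.

Step 4
Reactants: 5 5-(benzyloxy)-1,2-dimethoxy-3-(methoxymethoxy)benzene
Product: 6 5-(benzyloxy)-2,3-dimethoxyphenol
Conditions: conc. HCl (cat.), MeOH, 45 °C
Reagents that add atoms: none
Why: Acid-catalysed transacetalisation with methanol removes only the MOM group, since aryl benzyl and aryl methyl ethers need far stronger acid, and the large excess of methanol captures the methoxymethyl cation before it can alkylate the electron-rich ring.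

Step 5
Reactants: 6 5-(benzyloxy)-2,3-dimethoxyphenol
Product: 8 6-(benzyloxy)-2-hydroxy-3,4-dimethoxybenzaldehyde, via salicyl alcohol 7 (not isolated)
Conditions: MgCl2 (anhydrous), Et3N, (CH2O)n, MeCN, reflux; 1 M HCl work-up
Reagents that add atoms: paraformaldehyde (reacts as formaldehyde), C=O
Why: Casnati–Skattebøl ortho-formylation, in which formaldehyde bound to the magnesium phenoxide is delivered through a six-membered chelate to C6, the only unsubstituted ortho carbon, and a second formaldehyde oxidises the benzylic alkoxide of 7 by Oppenauer-type hydride transfer, so neither the para position nor the ethers are touched.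

Step 6
Reactants: 9 methyl 3,5-dihydroxy-4-methoxybenzoate
Product: 10 methyl 3,5-bis(benzyloxy)-4-methoxybenzoate
Conditions: BnBr (2.4 equiv), K2CO3, DMF, 60 °C
Reagents that add atoms: benzyl bromide, BrCc1ccccc1
Why: Double Williamson ether synthesis on the two equivalent phenols, with the methyl ester inert to carbonate in DMF.

Step 7
Reactants: 10 methyl 3,5-bis(benzyloxy)-4-methoxybenzoate
Product: 11 [3,5-bis(benzyloxy)-4-methoxyphenyl]methanol
Conditions: LiAlH4, THF, 0 °C to rt; aqueous work-up
Reagents that add atoms: none
Why: Hydride reduction of the aromatic ester to the primary alcohol, which leaves aryl ethers untouched.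

Step 8
Reactants: 11 [3,5-bis(benzyloxy)-4-methoxyphenyl]methanol
Product: 12 3,5-bis(benzyloxy)-4-methoxybenzaldehyde
Conditions: MnO2 (activated, excess), CH2Cl2, rt
Reagents that add atoms: none
Why: Heterogeneous MnO2 oxidation is selective for benzylic alcohols and stops at the aldehyde.

Step 9
Reactants: 12 3,5-bis(benzyloxy)-4-methoxybenzaldehyde; 13 nitromethane
Product: 15 (E)-1,3-bis(benzyloxy)-2-methoxy-5-(2-nitroethenyl)benzene, via nitro alcohol 14 (not isolated)
Conditions: NH4OAc, AcOH, 95 °C (13 in excess)
Reagents that add atoms: none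
Why: Henry (nitroaldol) condensation under ammonium acetate buffering, in which the racemic nitro alcohol 14 dehydrates at once and the conjugated E-alkene forms under thermodynamic control because it keeps the aryl and nitro groups apart.

Step 10
Reactants: 8 6-(benzyloxy)-2-hydroxy-3,4-dimethoxybenzaldehyde; 15 (E)-1,3-bis(benzyloxy)-2-methoxy-5-(2-nitroethenyl)benzene
Product: 18 5-(benzyloxy)-2-[3,5-bis(benzyloxy)-4-methoxyphenyl]-7,8-dimethoxy-3-nitro-2H-chromene (racemic), via oxa-Michael adduct 16 (not isolated), via nitrochromanol 17 (not isolated)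
Conditions: 15 (1.3 equiv), DABCO (1.0 equiv), 4 Å MS, MeCN (ca. 1 M), 60 °C
Reagents that add atoms: none
Why: DABCO deprotonates the hydrogen-bonded phenol of 8, and the phenoxide adds to the benzylic β-carbon of 15, the only position that the nitro group polarises for nucleophilic attack, so O1–C2 is formed first and the nitronate of 16 results (oxa-Michael addition). The nitronate carbon C3 now sits next to the ortho formyl group and attacks it in an intramolecular Henry reaction, a 6-(enolexo)-exo-trig closure of ring C that forms C3–C4 and gives 17; E1cB loss of water, pulled by conjugation of the nitroalkene with ring A and by the sieves, drains the two reversible additions towards 18. The closest known reaction type is the tertiary-amine-promoted condensation of salicylaldehydes with β-nitrostyrenes to 2-aryl-3-nitro-2H-chromenes. C2 is the only stereocentre left in 18; nothing chiral is present, so it forms as a racemate, which is harmless because C2 becomes sp2 in step 11, and the centres at C3 and C4 of 17 vanish on dehydration. The step needs regioselectivity (O to C2, C3 to C4), fixed by the polarity of the nitroalkene, and chemoselectivity for a single O-nucleophile, secured because every other hydroxyl is benzylated or methylated. Its weak point is the aldehyde, which is flanked by O-2 and O-6 and deactivated by three donor oxygens, and this is met by high concentration, heating, a full equivalent of DABCO and a small excess of 15.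

Step 11
Reactants: 18 5-(benzyloxy)-2-[3,5-bis(benzyloxy)-4-methoxyphenyl]-7,8-dimethoxy-3-nitro-2H-chromene
Product: 21 5-(benzyloxy)-2-[3,5-bis(benzyloxy)-4-methoxyphenyl]-3-hydroxy-7,8-dimethoxy-4H-chromen-4-one, via nitro epoxide 19 (not isolated), via ketol 20 (not isolated)
Conditions: 30% aq H2O2 (excess), 2 M aq NaOH, THF–MeOH, 0 °C to rt; then dilute HCl
Reagents that add atoms: hydrogen peroxide, OO; sodium hydroxide, [Na+].[OH-]
Why: Hydroperoxide anion adds to C4 of the nitroalkene and the nitronate closes to nitro epoxide 19 (Weitz–Scheffer epoxidation), hydroxide opens it at the benzylic C4 with expulsion of nitrite to give ketol 20, and the enediolate of 20 is oxidised by excess peroxide to the 3,4-dione whose stable enol is flavonol 21, a known conversion of 2-aryl-3-nitro-2H-chromenes in which the uncontrolled racemic centres of 19 and 20 and the C2 centre are all erased.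

Step 12
Reactants: 21 5-(benzyloxy)-2-[3,5-bis(benzyloxy)-4-methoxyphenyl]-3-hydroxy-7,8-dimethoxy-4H-chromen-4-one
Product: 22 2-(3,5-dihydroxy-4-methoxyphenyl)-3,5-dihydroxy-7,8-dimethoxy-4H-chromen-4-one (target)
Conditions: H2 (1 atm), Pd/C (10%), THF–MeOH, rt
Reagents that add atoms: none
Why: Catalytic hydrogenolysis cleaves the three aryl benzyl ethers in one operation, while the methyl ethers and the C2=C3 bond of the 3-hydroxypyranone are inert at atmospheric pressure.

Compound list
1 | 3-hydroxy-4,5-dimethoxybenzaldehyde | COc1cc(C=O)cc(O)c1OC | starting material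
2 | 3,4-dimethoxy-5-(methoxymethoxy)benzaldehyde | COCOc1cc(C=O)cc(OC)c1OC | intermediate
3 | 3,4-dimethoxy-5-(methoxymethoxy)phenyl formate | COCOc1cc(OC=O)cc(OC)c1OC | intermediate (not isolated)
4 | 3,4-dimethoxy-5-(methoxymethoxy)phenol | COCOc1cc(O)cc(OC)c1OC | intermediate
5 | 5-(benzyloxy)-1,2-dimethoxy-3-(methoxymethoxy)benzene | COCOc1cc(OCc2ccccc2)cc(OC)c1OC | intermediate
6 | 5-(benzyloxy)-2,3-dimethoxyphenol | COc1cc(OCc2ccccc2)cc(O)c1OC | intermediate
7 | 3-(benzyloxy)-2-(hydroxymethyl)-5,6-dimethoxyphenol | COc1cc(OCc2ccccc2)c(CO)c(O)c1OC | intermediate (not isolated)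
8 | 6-(benzyloxy)-2-hydroxy-3,4-dimethoxybenzaldehyde | COc1cc(OCc2ccccc2)c(C=O)c(O)c1OC | intermediate
9 | methyl 3,5-dihydroxy-4-methoxybenzoate | COC(=O)c1cc(O)c(OC)c(O)c1 | starting material
10 | methyl 3,5-bis(benzyloxy)-4-methoxybenzoate | COC(=O)c1cc(OCc2ccccc2)c(OC)c(OCc2ccccc2)c1 | intermediate
11 | [3,5-bis(benzyloxy)-4-methoxyphenyl]methanol | COc1c(OCc2ccccc2)cc(CO)cc1OCc1ccccc1 | intermediate
12 | 3,5-bis(benzyloxy)-4-methoxybenzaldehyde | COc1c(OCc2ccccc2)cc(C=O)cc1OCc1ccccc1 | intermediate
13 | nitromethane | C[N+](=O)[O-] | starting material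
14 | 1-[3,5-bis(benzyloxy)-4-methoxyphenyl]-2-nitroethan-1-ol (racemic) | COc1c(OCc2ccccc2)cc(C(O)C[N+](=O)[O-])cc1OCc1ccccc1 | intermediate (not isolated)
15 | (E)-1,3-bis(benzyloxy)-2-methoxy-5-(2-nitroethenyl)benzene | COc1c(OCc2ccccc2)cc(/C=C/[N+](=O)[O-])cc1OCc1ccccc1 | intermediate
16 | 6-(benzyloxy)-2-{1-[3,5-bis(benzyloxy)-4-methoxyphenyl]-2-nitroethoxy}-3,4-dimethoxybenzaldehyde (racemic; present as its nitronate) | COc1cc(OCc2ccccc2)c(C=O)c(OC(C[N+](=O)[O-])c2cc(OCc3ccccc3)c(OC)c(OCc3ccccc3)c2)c1OC | intermediate (not isolated)
17 | 5-(benzyloxy)-2-[3,5-bis(benzyloxy)-4-methoxyphenyl]-7,8-dimethoxy-3-nitrochroman-4-ol (racemic, relative configuration not controlled) | COc1cc(OCc2ccccc2)c2C(O)C([N+](=O)[O-])C(c3cc(OCc4ccccc4)c(OC)c(OCc4ccccc4)c3)Oc2c1OC | intermediate (not isolated)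
18 | 5-(benzyloxy)-2-[3,5-bis(benzyloxy)-4-methoxyphenyl]-7,8-dimethoxy-3-nitro-2H-chromene (racemic at C2) | COc1cc(OCc2ccccc2)c2C=C([N+](=O)[O-])C(c3cc(OCc4ccccc4)c(OC)c(OCc4ccccc4)c3)Oc2c1OC | intermediate
19 | 5-(benzyloxy)-2-[3,5-bis(benzyloxy)-4-methoxyphenyl]-3,4-epoxy-7,8-dimethoxy-3-nitrochroman (racemic, relative configuration not controlled) | COc1cc(OCc2ccccc2)c2C3OC3([N+](=O)[O-])C(c3cc(OCc4ccccc4)c(OC)c(OCc4ccccc4)c3)Oc2c1OC | intermediate (not isolated)
20 | 5-(benzyloxy)-2-[3,5-bis(benzyloxy)-4-methoxyphenyl]-4-hydroxy-7,8-dimethoxychroman-3-one (racemic, relative configuration not controlled) | COc1cc(OCc2ccccc2)c2C(O)C(=O)C(c3cc(OCc4ccccc4)c(OC)c(OCc4ccccc4)c3)Oc2c1OC | intermediate (not isolated)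
21 | 5-(benzyloxy)-2-[3,5-bis(benzyloxy)-4-methoxyphenyl]-3-hydroxy-7,8-dimethoxy-4H-chromen-4-one | COc1cc(OCc2ccccc2)c2c(=O)c(O)c(-c3cc(OCc4ccccc4)c(OC)c(OCc4ccccc4)c3)oc2c1OC | intermediate
22 | 2-(3,5-dihydroxy-4-methoxyphenyl)-3,5-dihydroxy-7,8-dimethoxy-4H-chromen-4-one (achiral) | COc1cc(O)c2c(=O)c(O)c(-c3cc(O)c(OC)c(O)c3)oc2c1OC | target

Total step count: 12.
Longest linear sequence: 8 steps (steps 1–5 and 10–12). The ring B branch (steps 6–9) joins at step 10.

Steps most likely to fail

**Step 10.** The Henry closure onto an aldehyde that is flanked by two oxygen substituents and deactivated by three donors may be slower than reversal of the oxa-Michael addition. The nitrostyrene would then be lost to amine-initiated oligomerisation. The fallback raises the electrophilicity of C4 by changing the acceptor from C=O to C=N–Ts.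
- It sets out from 8. Condensation with 4-methylbenzenesulfonamide (Ti(OEt)4, THF, reflux) should give (E)-N-[6-(benzyloxy)-2-hydroxy-3,4-dimethoxybenzylidene]-4-methylbenzenesulfonamide F1.
- With 15 and DABCO in toluene, the known oxa-Michael/aza-Henry/desulfonamidation sequence of salicyl N-tosylimines would pass through N-{5-(benzyloxy)-2-[3,5-bis(benzyloxy)-4-methoxyphenyl]-7,8-dimethoxy-3-nitrochroman-4-yl}-4-methylbenzenesulfonamide F2.
- E1cB loss of the sulfonamide brings it back to the route at 18.

**Step 11.** The cascade may stall after the epoxidation or after nitrite loss. Hydroxide may instead open the pyran ring by retro-oxa-Michael reaction, or excess alkaline peroxide may cleave the C2–C3 bond of the flavonol anion. The fallback separates the three events and takes the last oxidation away from peroxide.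
- It sets out from 18. Anhydrous t-BuOOH/DBU in toluene at 0 °C should stop at nitro epoxide 19, which is then isolated.
- Warm aqueous NaOAc in THF opens 19 at C4 with loss of nitrite. Ketol 20 can then equilibrate through its enediol to the conjugated dihydroflavonol (±)-trans-5-(benzyloxy)-2-[3,5-bis(benzyloxy)-4-methoxyphenyl]-3-hydroxy-7,8-dimethoxychroman-4-one F3.
- The classical dehydrogenation of dihydroflavonols with I2/KOAc in AcOH returns to the route at 21.

**Step 5.** Transfer of formaldehyde to a carbon squeezed between the magnesium phenoxide and the benzyloxy group may be slow. The benzylic alkoxide may also condense with a second electron-rich ring instead of being oxidised. The fallback brings in the formyl carbon by directed ortho-metalation before the MOM group is removed.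
- It sets out from 5. n-BuLi/TMEDA in THF (−78 to 0 °C) should lithiate the CH between OMOM and OBn, where both oxygen groups cooperate and MOM is the stronger director.
- A DMF quench gives 6-(benzyloxy)-3,4-dimethoxy-2-(methoxymethoxy)benzaldehyde F4.
- Catalytic HCl in MeOH cleaves the MOM group and rejoins the route at 8, which bypasses steps 4 and 5.

Further compounds
F1 | step 10 | (E)-N-[6-(benzyloxy)-2-hydroxy-3,4-dimethoxybenzylidene]-4-methylbenzenesulfonamide | COc1cc(OCc2ccccc2)c(/C=N/S(=O)(=O)c2ccc(C)cc2)c(O)c1OC
F2 | step 10 | N-{5-(benzyloxy)-2-[3,5-bis(benzyloxy)-4-methoxyphenyl]-7,8-dimethoxy-3-nitrochroman-4-yl}-4-methylbenzenesulfonamide (racemic, relative configuration not controlled) | COc1cc(OCc2ccccc2)c2C(NS(=O)(=O)c3ccc(C)cc3)C([N+](=O)[O-])C(c3cc(OCc4ccccc4)c(OC)c(OCc4ccccc4)c3)Oc2c1OC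
F3 | step 11 | (±)-trans-5-(benzyloxy)-2-[3,5-bis(benzyloxy)-4-methoxyphenyl]-3-hydroxy-7,8-dimethoxychroman-4-one (one enantiomer drawn) | COc1c(OCc2ccccc2)cc(cc1OCc1ccccc1)[C@@H]1[C@H](C(=O)c2c(OCc3ccccc3)cc(OC)c(OC)c2O1)O
F4 | step 5 | 6-(benzyloxy)-3,4-dimethoxy-2-(methoxymethoxy)benzaldehyde | COCOc1c(C=O)c(OCc2ccccc2)cc(OC)c1OC
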